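The flavanone is traced back to its flavone, whose ring C is cut at three bonds: C4a–C4, C4–C3 and O1–C2. Two features make this possible. C4 bears only its oxygen and is bonded to nothing but C4a and C3, so it can arrive as carbon monoxide; and the ring A fragment, a 2-iodoresorcinol with the methoxy group para to iodine, has a mirror plane through C4a and C7, so either hydroxyl can become O1 while the other ends up as the 5-OH. One palladium-catalysed carbonylative alkynylation–cyclisation therefore unites this unprotected iodoresorcinol, carbon monoxide and a ring B aryl acetylene that already carries the (E)-geranyl chain. C2 is set afterwards by asymmetric copper hydride reduction.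

Key step: step 8

Assumption: (S)-DTBM-SEGPHOS is taken as the ligand antipode whose copper hydride attacks the Re face of C2; C2 being the only stereocentre, the sense of induction rests on the catalyst alone, and the (R)-ligand would be used instead if the sense proved opposite.

Step 1
Reactants: 1 5-methoxybenzene-1,3-diol (5-methoxyresorcinol)
Product: 2 1-methoxy-3,5-bis(methoxymethoxy)benzene
Conditions: MOMCl (2.5 equiv), i-Pr2NEt (3 equiv), CH2Cl2, 0 °C to rt
Reagents that add atoms: chloromethyl methyl ether (MOMCl), COCCl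
Why: Williamson-type O-alkylation of both phenols with an α-chloro ether under amine base should give the bis-MOM ether, whose two acetal groups later direct lithiation to the carbon between them.

Step 2
Reactants: 2 1-methoxy-3,5-bis(methoxymethoxy)benzene
Product: 4 2-iodo-5-methoxy-1,3-bis(methoxymethoxy)benzene, via 2-lithio-5-methoxy-1,3-bis(methoxymethoxy)benzene 3 (not isolated)
Conditions: n-BuLi (1.1 equiv), THF, 0 °C; then I2, −78 °C to rt
Reagents that add atoms: iodine, [I][I]
Why: Directed ortho-metalation should occur at the C–H flanked and chelated by both OMOM groups (stronger directors than OMe), and iodine then quenches the aryllithium at that position.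

Step 3
Reactants: 4 2-iodo-5-methoxy-1,3-bis(methoxymethoxy)benzene
Product: 5 2-iodo-5-methoxybenzene-1,3-diol
Conditions: 3 M aq. HCl, MeOH, rt
Reagents that add atoms: none
Why: Acid-catalysed transacetalisation of the aryl MOM ethers to dimethoxymethane should free both phenols, dilute acid at room temperature in the absence of iodide being chosen so that the electron-rich C–I bond is not protonolysed.

Step 4
Reactants: 6 3-hydroxy-4-methoxybenzaldehyde (isovanillin)
Product: 7 5-(1,3-dioxolan-2-yl)-2-methoxyphenol
Conditions: ethylene glycol (3 equiv), p-TsOH·H2O (cat.), toluene, reflux, Dean–Stark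
Reagents that add atoms: ethylene glycol, OCCO
Why: Acid-catalysed acetalisation driven by azeotropic removal of water should mask the aldehyde, which would otherwise be attacked by n-BuLi in step 6.

Step 5
Reactants: 7 5-(1,3-dioxolan-2-yl)-2-methoxyphenol
Product: 8 2-[4-methoxy-3-(methoxymethoxy)phenyl]-1,3-dioxolane
Conditions: MOMCl (1.3 equiv), i-Pr2NEt (2 equiv), CH2Cl2, 0 °C to rt
Reagents that add atoms: chloromethyl methyl ether (MOMCl), COCCl
Why: Williamson-type O-alkylation under basic conditions, which the dioxolane tolerates, installs the MOM ether that serves as ortho-directing group in step 6 and as phenol protection up to the last step.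

Step 6
Reactants: 8 2-[4-methoxy-3-(methoxymethoxy)phenyl]-1,3-dioxolane; 9 (E)-geranyl bromide
Product: 13 2-[(2E)-3,7-dimethylocta-2,6-dien-1-yl]-4-methoxy-3-(methoxymethoxy)benzaldehyde, via aryllithium 10 (not isolated), via arylcopper 11 (not isolated), via geranylated dioxolane 12 (not isolated)
Conditions: n-BuLi (1.2 equiv), THF, −78 to 0 °C; CuBr·SMe2 (1.2 equiv), −78 to −40 °C; 9 (1.3 equiv), −78 °C to rt; then 1 M aq. HCl, THF, rt
Reagents that add atoms: water, O
Why: Directed ortho-metalation should take place at the only C–H ortho to OMOM, which is also flanked by the dioxolane; transmetalation to copper and allylic substitution at the primary carbon of 9 (SN2 rather than SN2′, the γ-carbon being fully substituted) should retain the E geometry, and dilute acid then hydrolyses the dioxolane much faster than the aryl MOM ether.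

Step 7
Reactants: 13 2-[(2E)-3,7-dimethylocta-2,6-dien-1-yl]-4-methoxy-3-(methoxymethoxy)benzaldehyde
Product: 14 1-ethynyl-2-[(2E)-3,7-dimethylocta-2,6-dien-1-yl]-4-methoxy-3-(methoxymethoxy)benzene
Conditions: dimethyl (1-diazo-2-oxopropyl)phosphonate (1.5 equiv), K2CO3 (2 equiv), MeOH, 0 °C to rt
Reagents that add atoms: dimethyl (1-diazo-2-oxopropyl)phosphonate (Ohira–Bestmann reagent), COP(=O)(OC)C(=[N+]=[N-])C(C)=O
Why: Seyferth–Gilbert homologation in its Ohira–Bestmann form, in which the diazomethylphosphonate anion released by methanolysis condenses with the non-enolisable aldehyde and loss of N2 with 1,2-hydrogen shift should give the terminal alkyne under conditions that leave the MOM ether and the geranyl chain untouched.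

Step 8
Reactants: 5 2-iodo-5-methoxybenzene-1,3-diol; 14 1-ethynyl-2-[(2E)-3,7-dimethylocta-2,6-dien-1-yl]-4-methoxy-3-(methoxymethoxy)benzene; 15 carbon monoxide
Product: 18 2-{2-[(2E)-3,7-dimethylocta-2,6-dien-1-yl]-4-methoxy-3-(methoxymethoxy)phenyl}-5-hydroxy-7-methoxy-4H-chromen-4-one, via ynone 16 (not isolated), via enaminone 17 (not isolated)
Conditions: PdCl2(PPh3)2 (5 mol%), CO (1 atm, balloon), Et2NH (solvent), 60 °C, no copper salt
Reagents that add atoms: none
Why: Zerovalent palladium, formed in situ from PdCl2(PPh3)2, inserts into the C–I bond of 5, CO insertion gives an aroyl–palladium species, and transfer of the amine-deprotonated alkyne 14 followed by reductive elimination forms C4a–C4 and C4–C3 as ynone 16. Diethylamine then adds to the β-carbon of the ynone (the future C2) to give β-amino enone 17, and one of the two equivalent ortho hydroxyls attacks that carbon and expels the amine, forming O1–C2 and closing ring C in a 6-endo mode (6-endo-dig counted on the ynone, addition–elimination on the enaminone). The closest known reaction type is the palladium-catalysed carbonylative Sonogashira coupling–cyclisation of 2-iodophenols with terminal alkynes to flavones. No stereocentre is formed. The step needs carbonylative rather than direct alkynylation, which the CO atmosphere, the copper-free medium and the electron-rich, doubly ortho-substituted aryl–palladium (fast CO insertion, slow direct coupling) should secure, and 6-endo rather than 5-exo (aurone) closure, which the enaminone pathway opened by the secondary amine secures. Site selectivity on ring A is not required, because the mirror symmetry of 5 makes both hydroxyls identical and the unused one emerges as the free 5-OH.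

Step 9
Reactants: 18 2-{2-[(2E)-3,7-dimethylocta-2,6-dien-1-yl]-4-methoxy-3-(methoxymethoxy)phenyl}-5-hydroxy-7-methoxy-4H-chromen-4-one
Product: 19 2-{2-[(2E)-3,7-dimethylocta-2,6-dien-1-yl]-4-methoxy-3-(methoxymethoxy)phenyl}-7-methoxy-5-(methoxymethoxy)-4H-chromen-4-one
Conditions: NaH (1.5 equiv), MOMCl (1.5 equiv), DMF, 0 °C to rt
Reagents that add atoms: chloromethyl methyl ether (MOMCl), COCCl
Why: Williamson-type O-alkylation after full deprotonation of the hydrogen-bonded 5-OH removes the acidic proton that would consume copper hydride, and uses the same group as on ring B so that one operation unmasks both phenols at the end.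

Step 10
Reactants: 19 2-{2-[(2E)-3,7-dimethylocta-2,6-dien-1-yl]-4-methoxy-3-(methoxymethoxy)phenyl}-7-methoxy-5-(methoxymethoxy)-4H-chromen-4-one
Product: 21 (2S)-2-{2-[(2E)-3,7-dimethylocta-2,6-dien-1-yl]-4-methoxy-3-(methoxymethoxy)phenyl}-7-methoxy-5-(methoxymethoxy)-2,3-dihydro-4H-chromen-4-one, via silyl enol ether 20 (not isolated)
Conditions: Cu(OAc)2·H2O (5 mol%), (S)-DTBM-SEGPHOS (5.5 mol%), (EtO)2MeSiH (3 equiv), toluene, 0 °C to rt; then AcOH, H2O, THF, 0 °C
Reagents that add atoms: none
Why: Asymmetric copper hydride conjugate reduction, in which the bisphosphine-ligated monovalent copper hydride formed from Cu(OAc)2 and the silane should add hydride to C2 of the chromone on the Re face selected by the chiral ligand (giving 2S) without touching the unactivated geranyl alkenes, the enolate being held as silyl enol ether 20 (no over-reduction, no ring opening) until mild acidic hydrolysis releases the ketone.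

Step 11
Reactants: 21 (2S)-2-{2-[(2E)-3,7-dimethylocta-2,6-dien-1-yl]-4-methoxy-3-(methoxymethoxy)phenyl}-7-methoxy-5-(methoxymethoxy)-2,3-dihydro-4H-chromen-4-one
Product: 22 (2S)-2-{2-[(2E)-3,7-dimethylocta-2,6-dien-1-yl]-3-hydroxy-4-methoxyphenyl}-5-hydroxy-7-methoxy-2,3-dihydro-4H-chromen-4-one
Conditions: 3 M aq. HCl, MeOH, rt to 40 °C
Reagents that add atoms: none
Why: Acid-catalysed cleavage of both aryl MOM acetals (transacetalisation to dimethoxymethane) should give the target, C2 being safe because it is not α to the carbonyl and acid, unlike base, does not trigger retro-oxa-Michael ring opening, while the mild temperature spares the geranyl chain.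

Compound list
1 | 5-methoxybenzene-1,3-diol (5-methoxyresorcinol) | COc1cc(O)cc(O)c1 | starting material
2 | 1-methoxy-3,5-bis(methoxymethoxy)benzene | COCOc1cc(OC)cc(OCOC)c1 | intermediate
3 | 2-lithio-5-methoxy-1,3-bis(methoxymethoxy)benzene | [Li]c1c(OCOC)cc(OC)cc1OCOC | intermediate
4 | 2-iodo-5-methoxy-1,3-bis(methoxymethoxy)benzene | COCOc1cc(OC)cc(OCOC)c1I | intermediate
5 | 2-iodo-5-methoxybenzene-1,3-diol | COc1cc(O)c(I)c(O)c1 | intermediate
6 | 3-hydroxy-4-methoxybenzaldehyde (isovanillin) | COc1ccc(C=O)cc1O | starting material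
7 | 5-(1,3-dioxolan-2-yl)-2-methoxyphenol | COc1ccc(C2OCCO2)cc1O | intermediate
8 | 2-[4-methoxy-3-(methoxymethoxy)phenyl]-1,3-dioxolane | COCOc1cc(C2OCCO2)ccc1OC | intermediate
9 | (E)-geranyl bromide, (2E)-1-bromo-3,7-dimethylocta-2,6-diene | CC(C)=CCC/C(C)=C/CBr | starting material
10 | [6-(1,3-dioxolan-2-yl)-3-methoxy-2-(methoxymethoxy)phenyl]lithium (aryllithium) | [Li]c1c(C2OCCO2)ccc(OC)c1OCOC | intermediate
11 | [6-(1,3-dioxolan-2-yl)-3-methoxy-2-(methoxymethoxy)phenyl]copper (arylcopper) | [Cu]c1c(C2OCCO2)ccc(OC)c1OCOC | intermediate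
12 | 2-{2-[(2E)-3,7-dimethylocta-2,6-dien-1-yl]-4-methoxy-3-(methoxymethoxy)phenyl}-1,3-dioxolane (geranylated dioxolane) | COCOc1c(OC)ccc(C2OCCO2)c1C/C=C(\C)CCC=C(C)C | intermediate
13 | 2-[(2E)-3,7-dimethylocta-2,6-dien-1-yl]-4-methoxy-3-(methoxymethoxy)benzaldehyde | COCOc1c(OC)ccc(C=O)c1C/C=C(\C)CCC=C(C)C | intermediate
14 | 1-ethynyl-2-[(2E)-3,7-dimethylocta-2,6-dien-1-yl]-4-methoxy-3-(methoxymethoxy)benzene | C#Cc1ccc(OC)c(OCOC)c1C/C=C(\C)CCC=C(C)C | intermediate
15 | carbon monoxide | [C-]#[O+] | starting material
16 | 1-(2,6-dihydroxy-4-methoxyphenyl)-3-{2-[(2E)-3,7-dimethylocta-2,6-dien-1-yl]-4-methoxy-3-(methoxymethoxy)phenyl}prop-2-yn-1-one (ynone) | COc1cc(O)c(C(=O)C#Cc2ccc(OC)c(OCOC)c2C/C=C(\C)CCC=C(C)C)c(O)c1 | intermediate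
17 | (2E)-3-(diethylamino)-1-(2,6-dihydroxy-4-methoxyphenyl)-3-{2-[(2E)-3,7-dimethylocta-2,6-dien-1-yl]-4-methoxy-3-(methoxymethoxy)phenyl}prop-2-en-1-one (enaminone) | COc1cc(O)c(C(=O)/C=C(/N(CC)CC)c2ccc(OC)c(OCOC)c2C/C=C(\C)CCC=C(C)C)c(O)c1 | intermediate
18 | 2-{2-[(2E)-3,7-dimethylocta-2,6-dien-1-yl]-4-methoxy-3-(methoxymethoxy)phenyl}-5-hydroxy-7-methoxy-4H-chromen-4-one | COc1cc(O)c2c(c1)oc(-c1ccc(OC)c(OCOC)c1C/C=C(\C)CCC=C(C)C)cc2=O | intermediate
19 | 2-{2-[(2E)-3,7-dimethylocta-2,6-dien-1-yl]-4-methoxy-3-(methoxymethoxy)phenyl}-7-methoxy-5-(methoxymethoxy)-4H-chromen-4-one | COc1cc(OCOC)c2c(c1)oc(-c1ccc(OC)c(OCOC)c1C/C=C(\C)CCC=C(C)C)cc2=O | intermediate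
20 | (2S)-4-{[diethoxy(methyl)silyl]oxy}-2-{2-[(2E)-3,7-dimethylocta-2,6-dien-1-yl]-4-methoxy-3-(methoxymethoxy)phenyl}-7-methoxy-5-(methoxymethoxy)-2H-chromene (silyl enol ether) | COc1cc(OCOC)c2c(c1)O[C@H](c1ccc(OC)c(OCOC)c1C/C=C(\C)CCC=C(C)C)C=C2O[Si](C)(OCC)OCC | intermediate
21 | (2S)-2-{2-[(2E)-3,7-dimethylocta-2,6-dien-1-yl]-4-methoxy-3-(methoxymethoxy)phenyl}-7-methoxy-5-(methoxymethoxy)-2,3-dihydro-4H-chromen-4-one | COc1cc(OCOC)c2c(c1)O[C@H](c1ccc(OC)c(OCOC)c1C/C=C(\C)CCC=C(C)C)CC2=O | intermediate
22 | (2S)-2-{2-[(2E)-3,7-dimethylocta-2,6-dien-1-yl]-3-hydroxy-4-methoxyphenyl}-5-hydroxy-7-methoxy-2,3-dihydro-4H-chromen-4-one (CNP0130331.1) | COc1cc(O)c2c(c1)O[C@H](c1ccc(OC)c(O)c1C/C=C(\C)CCC=C(C)C)CC2=O | target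

Total step count: 11 steps. Longest linear sequence: 8 steps (isovanillin 6 to target 22, steps 4 to 11); the ring A arm (steps 1 to 3) joins at step 8.

Steps most likely to fail

Step 8. The aroyl–palladium intermediate may be intercepted by diethylamine (amide formation), the alkyne may couple without CO uptake and then close 5-endo to a benzofuran, or oxidative addition to the electron-rich iodide may be slow. The fallback gives up the three-component assembly and closes ring C by oxa-Michael addition. It sets out from aldehyde 13. Commercial 1-(2,6-dihydroxy-4-methoxyphenyl)ethanone (CC(=O)c1c(O)cc(OC)cc1O) is mono-protected with MOMCl and i-Pr2NEt in CH2Cl2, the second hydroxyl staying hydrogen-bonded to the ketone and unreactive, to give 1-[2-hydroxy-4-methoxy-6-(methoxymethoxy)phenyl]ethanone F1. Claisen–Schmidt condensation of F1 with 13 (KOH, EtOH/H2O, rt) should give the (E)-2′-hydroxychalcone F2. NaOAc in refluxing EtOH should then close it to the racemic doubly MOM-protected flavanone F3. Preparative HPLC on a chiral stationary phase removes the (2R)-enantiomer F4 and delivers 21, where the route is rejoined before step 11.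

Step 10. Hydride transfer to the electron-rich chromone with its ortho-substituted 2-aryl group may be slow under the bulky chiral ligand, facial discrimination may be insufficient, or the enolate may open to the chalcone and erode the enantiomeric purity. The fallback separates reduction from stereocontrol and sets out from 19. Reduction with an achiral, more reactive copper hydride (Cu(OAc)2·H2O, 1,2-bis(diphenylphosphino)benzene, (EtO)2MeSiH, toluene, rt) should give the racemic silyl enol ether F5, and hydrolysis (AcOH, H2O, THF) the racemic flavanone F6. Kinetic resolution by Noyori-type asymmetric transfer hydrogenation (RuCl(p-cymene)[(R,R)-TsDPEN], HCO2H/Et3N, rt, stopped near half conversion) should then reduce the 2R ketone, for which hydride delivery to C4 is also anti to the C2 aryl group, to the cis-(2R,4R)-flavan-4-ol F7. The unreacted 2S ketone 21 is separated by chromatography, and the route is rejoined before step 11.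

Step 6. Lithiation may be incomplete or occur at another site, the copper-mediated substitution may proceed with allylic transposition or loss of E geometry, and the acidic hydrolysis may also remove some MOM ether. The fallback fixes the position through a C–Br bond and transfers the geranyl group by palladium catalysis, with no organolithium and no acetal. It sets out from isovanillin 6. Bromination (Br2, NaOAc, Fe powder, AcOH, rt), which enters C2 between the formyl and hydroxyl groups, gives 2-bromo-3-hydroxy-4-methoxybenzaldehyde F8. MOMCl and i-Pr2NEt give 2-bromo-4-methoxy-3-(methoxymethoxy)benzaldehyde F9. Stille coupling of F9 with (E)-geranyltributylstannane (CCCC[Sn](CCCC)(CCCC)C/C=C(\C)CCC=C(C)C; Pd(PPh3)4, LiCl, DMF, 90 °C) should deliver 13, where the route is rejoined before step 7.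

Further compounds
F1 | step 8 | 1-[2-hydroxy-4-methoxy-6-(methoxymethoxy)phenyl]ethanone | CC(=O)c1c(O)cc(OC)cc1OCOC
F2 | step 8 | (2E)-3-{2-[(2E)-3,7-dimethylocta-2,6-dien-1-yl]-4-methoxy-3-(methoxymethoxy)phenyl}-1-[2-hydroxy-4-methoxy-6-(methoxymethoxy)phenyl]prop-2-en-1-one | COc1cc(O)c(C(=O)/C=C/c2ccc(OC)c(OCOC)c2C/C=C(\C)CCC=C(C)C)c(OCOC)c1
F3 | step 8 | racemic 2-{2-[(2E)-3,7-dimethylocta-2,6-dien-1-yl]-4-methoxy-3-(methoxymethoxy)phenyl}-7-methoxy-5-(methoxymethoxy)-2,3-dihydro-4H-chromen-4-one | COc1cc(OCOC)c2c(c1)OC(c1ccc(OC)c(OCOC)c1C/C=C(\C)CCC=C(C)C)CC2=O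
F4 | step 8 | (2R)-2-{2-[(2E)-3,7-dimethylocta-2,6-dien-1-yl]-4-methoxy-3-(methoxymethoxy)phenyl}-7-methoxy-5-(methoxymethoxy)-2,3-dihydro-4H-chromen-4-one | COc1cc(OCOC)c2c(c1)O[C@@H](c1ccc(OC)c(OCOC)c1C/C=C(\C)CCC=C(C)C)CC2=O
F5 | step 10 | racemic 4-{[diethoxy(methyl)silyl]oxy}-2-{2-[(2E)-3,7-dimethylocta-2,6-dien-1-yl]-4-methoxy-3-(methoxymethoxy)phenyl}-7-methoxy-5-(methoxymethoxy)-2H-chromene | COc1cc(OCOC)c2c(c1)OC(c1ccc(OC)c(OCOC)c1C/C=C(\C)CCC=C(C)C)C=C2O[Si](C)(OCC)OCC
F6 | step 10 | racemic 2-{2-[(2E)-3,7-dimethylocta-2,6-dien-1-yl]-4-methoxy-3-(methoxymethoxy)phenyl}-7-methoxy-5-(methoxymethoxy)-2,3-dihydro-4H-chromen-4-one | COc1cc(OCOC)c2c(c1)OC(c1ccc(OC)c(OCOC)c1C/C=C(\C)CCC=C(C)C)CC2=O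
F7 | step 10 | (2R,4R)-2-{2-[(2E)-3,7-dimethylocta-2,6-dien-1-yl]-4-methoxy-3-(methoxymethoxy)phenyl}-7-methoxy-5-(methoxymethoxy)-3,4-dihydro-2H-chromen-4-ol | COc1cc(OCOC)c2c(c1)O[C@@H](c1ccc(OC)c(OCOC)c1C/C=C(\C)CCC=C(C)C)C[C@H]2O
F8 | step 6 | 2-bromo-3-hydroxy-4-methoxybenzaldehyde | COc1ccc(C=O)c(Br)c1O
F9 | step 6 | 2-bromo-4-methoxy-3-(methoxymethoxy)benzaldehyde | COCOc1c(OC)ccc(C=O)c1Br
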